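**Retrosynthetic overview**
1. Target 11 is cut at the enone C=C (Claisen–Schmidt) into methyl ketone 5 (dihydrobenzofuran half) and aldehyde 9 (chroman half).
2. Ketone 5 is cut at the ring O–C2 bond: enantioselective epoxidation of ortho-prenylphenol 3, then 5-exo opening by the phenol oxygen, forms the ring and the (R) centre.
3. Prenylphenol 3 comes from 2,4-dihydroxyacetophenone 1 and 2-methylbut-3-en-2-ol 2 by Friedel–Crafts prenylation at C-5.
4. Aldehyde 9 comes from 4-hydroxybenzaldehyde 6 and isoprene 7 by acid-mediated ortho-prenylation and hydroalkoxylation.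
5. Ring order: the chroman ring and the dihydrofuran ring are each closed on their own fragment; no ring is formed after the two halves are joined.

Assumption: the target is (R) at C-2 of the dihydrobenzofuran and (E) at the enone; in step 2 whichever mirror-image form of the peptide delivers the (S)-epoxide on screening is used.

**Step 1**
Reactants: 1 1-(2,4-dihydroxyphenyl)ethan-1-one; 2 2-methylbut-3-en-2-ol
Product: 3 1-[2,4-dihydroxy-5-(3-methylbut-2-en-1-yl)phenyl]ethan-1-one
Conditions: BF3·OEt2 (0.3 equiv), 1,4-dioxane, rt, 16 h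
Reagents that add atoms: none
Why: Friedel–Crafts allylic alkylation; the tertiary allyl cation reacts through its primary terminus at C-5 (para to the 2-OH, ortho to the 4-OH), which is less hindered than C-3, and the minor 3-prenyl isomer is removed by chromatography; no stereocenter is formed.

**Step 2**
Reactants: 3 1-[2,4-dihydroxy-5-(3-methylbut-2-en-1-yl)phenyl]ethan-1-one
Product: 5 1-[(2R)-6-hydroxy-2-(2-hydroxypropan-2-yl)-2,3-dihydro-1-benzofuran-5-yl]ethan-1-one, via (S)-epoxide 4 (not isolated)
Conditions: Boc-Asp-Pro-Val-NH-CH(CH3)Ph (free Asp side-chain CO2H, 10 mol%; Val and phenylethyl centres opposite in configuration to both Asp and Pro; whichever enantiomer gives (S)-epoxide 4), HOBt (10 mol%), DIC (1.5 equiv), 30% aq H2O2 (1.2 equiv), CHCl3, 4 °C; then K2CO3 (20 mol%), MeOH, 0 °C to rt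
Reagents that add atoms: hydrogen peroxide, OO
Why: Proposed new method: a phenol-directed, aspartyl-peptide peracid-catalysed enantioselective epoxidation of an ortho-prenylphenol, telescoped with base-catalysed 5-exo-tet cycloetherification. DIC/H2O2 turns the Asp side chain into a transient peracid held in a β-turn. The free 4-OH of 3 (the 2-OH is locked in an H-bond to the acetyl C=O) donates an H-bond to a backbone amide carbonyl, so the prenyl alkene three bonds away sits under the peracid and receives oxygen on one face, giving (S)-epoxide 4. Catalytic K2CO3 then forms the phenoxide, which opens the epoxide at the secondary carbon anti to the C–O bond (inversion), making the ring C–O bond and the (R) centre, while the tertiary carbon keeps the delivered oxygen as the carbinol. The closest known reaction type is hydroxyl- and carbamate-directed asymmetric epoxidation by aspartyl-peptide peracids (allylic alcohols and carbamates, not phenols), together with the racemic peracid epoxidation–cyclisation of ortho-prenylphenols.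

**Step 3**
Reactants: 6 4-hydroxybenzaldehyde; 7 isoprene (2-methylbuta-1,3-diene)
Product: 9 2,2-dimethyl-3,4-dihydro-2H-chromene-6-carbaldehyde, via ortho-prenylphenol 8 (not isolated)
Conditions: 85% H3PO4, toluene–heptane, 30–35 °C, 20 h
Reagents that add atoms: none
Why: Acid-mediated Friedel–Crafts ortho-prenylation is followed by Markovnikov intramolecular hydroalkoxylation of the prenyl alkene by the phenol, which closes the 2,2-dimethylchroman; no stereocenter is formed.

**Step 4**
Reactants: 5 1-[(2R)-6-hydroxy-2-(2-hydroxypropan-2-yl)-2,3-dihydro-1-benzofuran-5-yl]ethan-1-one; 9 2,2-dimethyl-3,4-dihydro-2H-chromene-6-carbaldehyde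
Product: 11 (2E)-3-(2,2-dimethyl-3,4-dihydro-2H-chromen-6-yl)-1-[(2R)-6-hydroxy-2-(2-hydroxypropan-2-yl)-2,3-dihydro-1-benzofuran-5-yl]prop-2-en-1-one, via β-hydroxy ketone 10 (not isolated)
Conditions: KOH (50% aq), EtOH, 0 °C to rt, 24 h
Reagents that add atoms: none
Why: Claisen–Schmidt condensation of the only enolisable ketone with a non-enolisable aldehyde; E1cB dehydration gives the conjugated (E)-enone, hydroxide is regenerated so water is the only co-product, and the ether-bearing C-2 centre is not epimerisable under these conditions.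

**Compound list**
1 | 1-(2,4-dihydroxyphenyl)ethan-1-one | CC(=O)c1ccc(O)cc1O | starting material
2 | 2-methylbut-3-en-2-ol | CC(C)(O)C=C | starting material
3 | 1-[2,4-dihydroxy-5-(3-methylbut-2-en-1-yl)phenyl]ethan-1-one | CC(=O)c1cc(CC=C(C)C)c(O)cc1O | intermediate
4 | 1-(5-{[(2S)-3,3-dimethyloxiran-2-yl]methyl}-2,4-dihydroxyphenyl)ethan-1-one (not isolated) | CC(=O)c1cc(C[C@@H]2OC2(C)C)c(O)cc1O | intermediate
5 | 1-[(2R)-6-hydroxy-2-(2-hydroxypropan-2-yl)-2,3-dihydro-1-benzofuran-5-yl]ethan-1-one | CC(=O)c1cc2c(cc1O)O[C@@H](C(C)(C)O)C2 | intermediate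
6 | 4-hydroxybenzaldehyde | O=Cc1ccc(O)cc1 | starting material
7 | isoprene (2-methylbuta-1,3-diene) | C=CC(C)=C | starting material
8 | 4-hydroxy-3-(3-methylbut-2-en-1-yl)benzaldehyde (not isolated) | CC(C)=CCc1cc(C=O)ccc1O | intermediate
9 | 2,2-dimethyl-3,4-dihydro-2H-chromene-6-carbaldehyde | CC1(C)CCc2cc(C=O)ccc2O1 | intermediate
10 | 3-(2,2-dimethyl-3,4-dihydro-2H-chromen-6-yl)-3-hydroxy-1-[(2R)-6-hydroxy-2-(2-hydroxypropan-2-yl)-2,3-dihydro-1-benzofuran-5-yl]propan-1-one, both carbinol epimers (not isolated) | CC1(C)CCc2cc(C(O)CC(=O)c3cc4c(cc3O)O[C@@H](C(C)(C)O)C4)ccc2O1 | intermediate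
11 | (2E)-3-(2,2-dimethyl-3,4-dihydro-2H-chromen-6-yl)-1-[(2R)-6-hydroxy-2-(2-hydroxypropan-2-yl)-2,3-dihydro-1-benzofuran-5-yl]prop-2-en-1-one | CC1(C)CCc2cc(/C=C/C(=O)c3cc4c(cc3O)O[C@@H](C(C)(C)O)C4)ccc2O1 | target

**Totals**
Total step count: 4. Longest linear sequence: 3 steps (1 → 3 → 5 → 11); aldehyde 9 is made in one parallel step.

**Steps most likely to fail**

Step 2 (proposed new method). The risks are low enantioselectivity if the phenol is not recognised by the peptide, acid-promoted 6-endo opening of epoxide 4 to the 3-hydroxychroman before the base stage, and slow Baeyer–Villiger or Dakin-type oxidation of the hydroxyaryl ketone. The enantiomeric excess of 5 would be measured by chiral HPLC and raised by recrystallisation. The fallback uses known chemistry, sets out from 3 and comes back at 5. The non-chelated 4-OH of 3 is silylated (iPr3SiCl, imidazole, DMF) to give 1-{2-hydroxy-5-(3-methylbut-2-en-1-yl)-4-[tri(propan-2-yl)silyloxy]phenyl}ethan-1-one F1. Shi epoxidation with the L-series (enantiomeric) fructose-derived ketone, Oxone (2KHSO5·KHSO4·K2SO4), K2CO3 and Bu4NHSO4 in MeCN–dimethoxymethane/aqueous Na2B4O7 buffer at 0 °C then gives 1-{5-{[(2S)-3,3-dimethyloxiran-2-yl]methyl}-2-hydroxy-4-[tri(propan-2-yl)silyloxy]phenyl}ethan-1-one F2. The D-fructose-derived ketone would give the (R)-epoxide and hence the wrong enantiomer. Bu4NF in THF removes the silyl group, and the freed phenoxide closes 5-exo with inversion to 5.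

Step 1. The risks are a modest yield from competing C-3 prenylation, bis-prenylation and acid cyclisation to chromans. The fallback sets out from 1 and comes back at 3. Bromination of 1 (NBS, MeCN, 0 °C) gives 1-(5-bromo-2,4-dihydroxyphenyl)ethan-1-one F3. Protection of the non-chelated 4-OH (MOMCl, K2CO3, acetone) gives 1-[5-bromo-2-hydroxy-4-(methoxymethoxy)phenyl]ethan-1-one F4. Stille coupling with tributyl(3-methylbut-2-en-1-yl)stannane (Pd(PPh3)4, DMF, 90 °C) gives 1-[2-hydroxy-4-(methoxymethoxy)-5-(3-methylbut-2-en-1-yl)phenyl]ethan-1-one F5. Dilute HCl in MeOH at rt removes the acetal and returns 3 as a single regioisomer.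

Step 3. The risks are low conversion of the deactivated phenol, isoprene oligomerisation and Prins-type reaction at the aldehyde. The fallback sets out from 6 and comes back at 9. O-Alkylation of 6 with 3-chloro-3-methylbut-1-yne (K2CO3, KI (cat.), CuI (cat.), acetone, reflux) gives 4-[(2-methylbut-3-yn-2-yl)oxy]benzaldehyde F6. Heating in N,N-diethylaniline at 190 °C (propargyl Claisen rearrangement, 1,5-H shift, 6π-electrocyclisation) gives 2,2-dimethyl-2H-chromene-6-carbaldehyde F7. Chemoselective alkene hydrogenation (H2 1 atm, 10% Pd/C, Ph2S (cat.), EtOAc, rt) then gives 9 with the aldehyde intact.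

**Further compounds**
F1 | step 2 | 1-{2-hydroxy-5-(3-methylbut-2-en-1-yl)-4-[tri(propan-2-yl)silyloxy]phenyl}ethan-1-one | CC(=O)c1cc(CC=C(C)C)c(O[Si](C(C)C)(C(C)C)C(C)C)cc1O
F2 | step 2 | 1-{5-{[(2S)-3,3-dimethyloxiran-2-yl]methyl}-2-hydroxy-4-[tri(propan-2-yl)silyloxy]phenyl}ethan-1-one | CC(=O)c1cc(C[C@@H]2OC2(C)C)c(O[Si](C(C)C)(C(C)C)C(C)C)cc1O
F3 | step 1 | 1-(5-bromo-2,4-dihydroxyphenyl)ethan-1-one | CC(=O)c1cc(Br)c(O)cc1O
F4 | step 1 | 1-[5-bromo-2-hydroxy-4-(methoxymethoxy)phenyl]ethan-1-one | CC(=O)c1cc(Br)c(OCOC)cc1O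
F5 | step 1 | 1-[2-hydroxy-4-(methoxymethoxy)-5-(3-methylbut-2-en-1-yl)phenyl]ethan-1-one | CC(=O)c1cc(CC=C(C)C)c(OCOC)cc1O
F6 | step 3 | 4-[(2-methylbut-3-yn-2-yl)oxy]benzaldehyde | CC(C)(C#C)Oc1ccc(C=O)cc1
F7 | step 3 | 2,2-dimethyl-2H-chromene-6-carbaldehyde | CC1(C)C=Cc2cc(C=O)ccc2O1
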